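**Plan**

- Retrosynthesis first cuts the ether oxygens (three benzyl groups and the C5 methyl of the new ring A), then the C4a–C5 and C8–C8a bonds of ring A of the methoxylated flavone unit.
- This cut is possible because ring A (C4a, C5, C6, C7, C8, C8a) carries oxygen on C5 and C7 and shares its C4a–C8a bond with the 2-aryl-4-pyranone ring C (O1, C2, C3, C4, C4a, C8a). C5–C8 therefore map onto a 1,1-dimethoxy-3-silyloxybutadiene, and C4a=C8a onto the C5=C6 bond of a monocyclic pyranone bearing a phenylsulfinyl group at the future C4a.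
- The remaining cuts are the biaryl bond between C3' of ring B and C8 of the apigenin unit (Suzuki–Miyaura) and the C2–C3 and O1–C6 bonds of the monocyclic pyranone (enaminone enolate acylation, then ring closure).
- Forward: ring C is closed as a pyranone on the bromodimethoxyphenyl ring B, the biaryl bond to 8-iodo-tri-O-benzylapigenin is made, sulfur is oxidised, ring A is annulated by cycloaddition and double elimination, and the ethers are cleaved.
- The target has no stereocentre. The racemic sulfoxide sulfur and the two ring-fusion carbons of the cycloadduct are erased when ring A aromatises.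

Key step: step 11

Assumption: the biaryl axis between C3' and C8 of the apigenin unit is taken as freely rotating (the target is drawn without axial descriptors), and commercial 3-bromo-4,5-dimethoxybenzoic acid is used so that the pyranone can be built through the acid chloride.

**Route**

Step 1
Reactants: 1 apigenin
Product: 2 5,7-bis(benzyloxy)-2-[4-(benzyloxy)phenyl]-4H-chromen-4-one
Conditions: BnBr (4 equiv), K2CO3, DMF, 80 °C
Reagents that add atoms: benzyl bromide, BrCc1ccccc1
Why: Williamson etherification of the three phenoxides, in which the hydrogen-bonded C5 hydroxyl reacts last and is driven to completion by excess bromide and heat, so that no free phenol remains to misdirect the iodination or quench later base-mediated steps.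

Step 2
Reactants: 2 5,7-bis(benzyloxy)-2-[4-(benzyloxy)phenyl]-4H-chromen-4-one
Product: 3 5,7-bis(benzyloxy)-2-[4-(benzyloxy)phenyl]-8-iodo-4H-chromen-4-one
Conditions: I2, CF3CO2Ag, CH2Cl2, 0 °C to rt
Reagents that add atoms: iodine, [I][I]
Why: Electrophilic aromatic iodination by the acyl hypoiodite formed from I2 and CF3CO2Ag should occur at C8, the most nucleophilic and least shielded position of a fully O-alkylated 5,7-dioxygenated flavone (ortho to the C7 ether and the ring oxygen, para to the C5 ether), while the deactivated 4-benzyloxyphenyl ring and C3 stay untouched.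

Step 3
Reactants: 4 1-(phenylsulfanyl)propan-2-one
Product: 5 (Z)-4-(dimethylamino)-3-(phenylsulfanyl)but-3-en-2-one
Conditions: Me2NCH(OMe)2 (1.1 equiv), toluene, 60 °C
Reagents that add atoms: N,N-dimethylformamide dimethyl acetal, COC(OC)N(C)C
Why: Enaminone formation by condensation of the amide acetal with an active methylene should take place only at the sulfur-activated CH2, which is far more acidic than the methyl group, leaving the methyl group free for the enolisation of step 5.

Step 4
Reactants: 6 3-bromo-4,5-dimethoxybenzoic acid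
Product: 7 3-bromo-4,5-dimethoxybenzoyl chloride
Conditions: (COCl)2, DMF (cat.), CH2Cl2, 0 °C to rt
Reagents that add atoms: oxalyl chloride, O=C(Cl)C(Cl)=O
Why: Acid chloride formation through the Vilsmeier-type chloroiminium species generated from oxalyl chloride and catalytic DMF, to which the aryl bromide and the methyl ethers are inert.

Step 5
Reactants: 5 (Z)-4-(dimethylamino)-3-(phenylsulfanyl)but-3-en-2-one; 7 3-bromo-4,5-dimethoxybenzoyl chloride
Product: 9 2-(3-bromo-4,5-dimethoxyphenyl)-5-(phenylsulfanyl)-4H-pyran-4-one, via diketo enaminone 8 (not isolated)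
Conditions: LiN(i-Pr)2 (2.2 equiv), 5 (2.2 equiv), THF, −78 °C; 7, −78 to 0 °C; aq. NH4Cl; then CF3CO2H, CH2Cl2, rt
Reagents that add atoms: none
Why: Crossed Claisen-type C-acylation of the kinetic lithium enolate of the vinylogous amide (its methyl group is the only enolisable site, and the second equivalent of enolate takes up the acidic diketone proton) followed by acid-promoted addition of the enol oxygen to the enaminone carbon and loss of dimethylamine (addition–elimination, 6-endo-trig) is an established way to close 2-substituted 4-pyranones.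

Step 6
Reactants: 9 2-(3-bromo-4,5-dimethoxyphenyl)-5-(phenylsulfanyl)-4H-pyran-4-one
Product: 10 2-[3,4-dimethoxy-5-(4,4,5,5-tetramethyl-1,3,2-dioxaborolan-2-yl)phenyl]-5-(phenylsulfanyl)-4H-pyran-4-one
Conditions: B2pin2, Pd(dppf)Cl2 (cat.), KOAc, 1,4-dioxane, 90 °C
Reagents that add atoms: bis(pinacolato)diboron, CC1(C)OB(OC1(C)C)B1OC(C)(C)C(C)(C)O1
Why: Miyaura borylation (oxidative addition of the aryl bromide to zerovalent palladium, then acetate-assisted transmetalation with the diboron) should proceed cleanly because the weak base KOAc leaves the pyranone closed and the aryl vinyl sulfide does not undergo C–S insertion under these conditions.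

Step 7
Reactants: 3 5,7-bis(benzyloxy)-2-[4-(benzyloxy)phenyl]-8-iodo-4H-chromen-4-one; 10 2-[3,4-dimethoxy-5-(4,4,5,5-tetramethyl-1,3,2-dioxaborolan-2-yl)phenyl]-5-(phenylsulfanyl)-4H-pyran-4-one
Product: 11 5,7-bis(benzyloxy)-2-[4-(benzyloxy)phenyl]-8-{2,3-dimethoxy-5-[4-oxo-5-(phenylsulfanyl)-4H-pyran-2-yl]phenyl}-4H-chromen-4-one
Conditions: Pd(OAc)2 (cat.), SPhos, K3PO4, 1,4-dioxane/H2O (10:1), 80 °C
Reagents that add atoms: none
Why: Suzuki–Miyaura coupling of the aryl iodide with the pinacol boronate, for which the bulky electron-rich biaryl phosphine is chosen to form the tri-ortho-substituted biaryl bond and K3PO4 in a largely organic medium to spare the base-sensitive pyranone; no stereocentre arises because the new axis is not configurationally fixed.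

Step 8
Reactants: 11 5,7-bis(benzyloxy)-2-[4-(benzyloxy)phenyl]-8-{2,3-dimethoxy-5-[4-oxo-5-(phenylsulfanyl)-4H-pyran-2-yl]phenyl}-4H-chromen-4-one
Product: 12 5,7-bis(benzyloxy)-2-[4-(benzyloxy)phenyl]-8-{2,3-dimethoxy-5-[4-oxo-5-(phenylsulfinyl)-4H-pyran-2-yl]phenyl}-4H-chromen-4-one (racemic at sulfur)
Conditions: mCPBA (1.0 equiv), CH2Cl2, −78 to −20 °C
Reagents that add atoms: meta-chloroperoxybenzoic acid, OOC(=O)c1cccc(Cl)c1
Why: Electrophilic sulfide oxidation with one equivalent of peracid at low temperature should stop at the sulfoxide, since the second oxidation is much slower, and the sulfur stereocentre forms without control as the racemate, which is of no consequence because sulfur is expelled in step 11.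

Step 9
Reactants: 13 1,1-dimethoxyethene
Product: 14 4,4-dimethoxybut-3-en-2-one
Conditions: AcCl, Et3N, Et2O, 0 °C to rt
Reagents that add atoms: acetyl chloride, CC(Cl)=O
Why: C-acylation of the nucleophilic ketene acetal by the acid chloride, followed by loss of HCl to the amine, should give the β,β-dimethoxy enone.

Step 10
Reactants: 14 4,4-dimethoxybut-3-en-2-one
Product: 15 1,1-dimethoxy-3-(trimethylsilyloxy)buta-1,3-diene
Conditions: LiN(i-Pr)2, THF, −78 °C; Me3SiCl, −78 °C to rt; distillation
Reagents that add atoms: chlorotrimethylsilane, C[Si](C)(C)Cl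
Why: Silyl enol ether formation by kinetic deprotonation of the methyl ketone (the only acidic C–H) and O-silylation of the lithium enolate should deliver the moisture-sensitive ketene-acetal diene, which is used freshly distilled.

Step 11
Reactants: 12 5,7-bis(benzyloxy)-2-[4-(benzyloxy)phenyl]-8-{2,3-dimethoxy-5-[4-oxo-5-(phenylsulfinyl)-4H-pyran-2-yl]phenyl}-4H-chromen-4-one (racemic at sulfur); 15 1,1-dimethoxy-3-(trimethylsilyloxy)buta-1,3-diene
Product: 19 5,7-bis(benzyloxy)-2-[4-(benzyloxy)phenyl]-8-[5-(7-hydroxy-5-methoxy-4-oxo-4H-chromen-2-yl)-2,3-dimethoxyphenyl]-4H-chromen-4-one, via cis-fused cycloadduct 16 (not isolated), via dihydrochromenone ketal 17 (not isolated), via silyl ether 18 (not isolated)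
Conditions: 15 (4 equiv), toluene, rt to 90 °C; then 1 M HCl, THF, rt
Reagents that add atoms: none
Why: Proposed new method: a normal-electron-demand, strongly asynchronous Diels–Alder reaction in which the CH2 terminus of the diene (largest HOMO coefficient, reinforced by the ketene-acetal and silyloxy donors) bonds to C6 of the pyranone, the unsubstituted β-carbon of the enone, and the ketene-acetal carbon bonds to the sulfinyl-bearing C5, which the carbonyl and sulfinyl groups activate together; these bonds become C8–C8a and C4a–C5 of the chromone. The closest known reactions are cycloadditions of 1,1-dialkoxy-3-silyloxybutadienes with halo- and sulfinylquinones and of dienes with 3-sulfinyl- or 3-acylchromones, which follow the same polarity and the same addition, elimination and aromatisation course. Ring A closes as a six-membered carbocycle by intermolecular [4+2] cycloaddition or, in the stepwise limit, by Mukaiyama–Michael addition at C6 followed by 6-(enolexo)-exo-trig closure of the sulfinyl-stabilised enolate onto the dialkoxycarbenium carbon, the same two bonds forming either way. Suprafacial addition gives the cis-fused adduct 16 with the sulfinyl group syn to the C8a hydrogen, its only β-hydrogen, so thermal syn-elimination of benzenesulfenic acid restores C4a=C8a with O1 still on C8a, 1,4-loss of methanol from the allylic ketal 17 aromatises the ring, and acidic work-up hydrolyses silyl ether 18 to the C7 phenol. The two carbon stereocentres and the sulfur centre are erased, so no facial selectivity is needed. The selectivity required is regiochemical and site-selective: the reverse orientation would lead to a 6,8-dioxygenated chromone and is disfavoured by the matched polarisation of diene and sulfinyl enone, while the C2=C3 bonds of both pyranone rings are aryl-substituted and unactivated and should not compete.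

Step 12
Reactants: 19 5,7-bis(benzyloxy)-2-[4-(benzyloxy)phenyl]-8-[5-(7-hydroxy-5-methoxy-4-oxo-4H-chromen-2-yl)-2,3-dimethoxyphenyl]-4H-chromen-4-one
Product: 20 5'-methoxybilobetin, 8-[5-(5,7-dihydroxy-4-oxo-4H-chromen-2-yl)-2,3-dimethoxyphenyl]-5,7-dihydroxy-2-(4-hydroxyphenyl)-4H-chromen-4-one
Conditions: BCl3 (10 equiv), C6HMe5 (10 equiv), CH2Cl2, −78 to 0 °C; MeOH, then H2O
Reagents that add atoms: none
Why: Lewis-acid ether cleavage in which BCl3 with pentamethylbenzene as a non-basic benzyl-cation scavenger removes the three aryl benzyl ethers at low temperature without C-benzylating the phloroglucinol rings, and on warming the boron chelate at the C4 carbonyl delivers chloride to the peri C5 methyl group (chelation-assisted demethylation), whereas the C4' and C5' methyl ethers have no neighbouring carbonyl and should persist.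

**Compound list**

1 | apigenin | O=c1cc(-c2ccc(O)cc2)oc2cc(O)cc(O)c12 | starting material
2 | 5,7-bis(benzyloxy)-2-[4-(benzyloxy)phenyl]-4H-chromen-4-one | O=c1cc(-c2ccc(OCc3ccccc3)cc2)oc2cc(OCc3ccccc3)cc(OCc3ccccc3)c12 | intermediate
3 | 5,7-bis(benzyloxy)-2-[4-(benzyloxy)phenyl]-8-iodo-4H-chromen-4-one | O=c1cc(-c2ccc(OCc3ccccc3)cc2)oc2c(I)c(OCc3ccccc3)cc(OCc3ccccc3)c12 | intermediate
4 | 1-(phenylsulfanyl)propan-2-one | CC(=O)CSc1ccccc1 | starting material
5 | (Z)-4-(dimethylamino)-3-(phenylsulfanyl)but-3-en-2-one (dimethylamino group trans to acetyl) | CC(=O)/C(Sc1ccccc1)=C/N(C)C | intermediate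
6 | 3-bromo-4,5-dimethoxybenzoic acid | COc1cc(C(=O)O)cc(Br)c1OC | starting material
7 | 3-bromo-4,5-dimethoxybenzoyl chloride | COc1cc(C(Cl)=O)cc(Br)c1OC | intermediate
8 | (Z)-1-(3-bromo-4,5-dimethoxyphenyl)-5-(dimethylamino)-4-(phenylsulfanyl)pent-4-ene-1,3-dione (formed in the flask, not isolated) | COc1cc(C(=O)CC(=O)/C(Sc2ccccc2)=C/N(C)C)cc(Br)c1OC | intermediate
9 | 2-(3-bromo-4,5-dimethoxyphenyl)-5-(phenylsulfanyl)-4H-pyran-4-one | COc1cc(-c2cc(=O)c(Sc3ccccc3)co2)cc(Br)c1OC | intermediate
10 | 2-[3,4-dimethoxy-5-(4,4,5,5-tetramethyl-1,3,2-dioxaborolan-2-yl)phenyl]-5-(phenylsulfanyl)-4H-pyran-4-one | COc1cc(-c2cc(=O)c(Sc3ccccc3)co2)cc(B2OC(C)(C)C(C)(C)O2)c1OC | intermediate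
11 | 5,7-bis(benzyloxy)-2-[4-(benzyloxy)phenyl]-8-{2,3-dimethoxy-5-[4-oxo-5-(phenylsulfanyl)-4H-pyran-2-yl]phenyl}-4H-chromen-4-one | COc1cc(-c2cc(=O)c(Sc3ccccc3)co2)cc(-c2c(OCc3ccccc3)cc(OCc3ccccc3)c3c(=O)cc(-c4ccc(OCc5ccccc5)cc4)oc23)c1OC | intermediate
12 | 5,7-bis(benzyloxy)-2-[4-(benzyloxy)phenyl]-8-{2,3-dimethoxy-5-[4-oxo-5-(phenylsulfinyl)-4H-pyran-2-yl]phenyl}-4H-chromen-4-one (racemic at sulfur) | COc1cc(-c2cc(=O)c(S(=O)c3ccccc3)co2)cc(-c2c(OCc3ccccc3)cc(OCc3ccccc3)c3c(=O)cc(-c4ccc(OCc5ccccc5)cc4)oc23)c1OC | intermediate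
13 | 1,1-dimethoxyethene | C=C(OC)OC | starting material
14 | 4,4-dimethoxybut-3-en-2-one | CC(=O)C=C(OC)OC | intermediate
15 | 1,1-dimethoxy-3-(trimethylsilyloxy)buta-1,3-diene | COC(OC)=CC(=C)O[Si](C)(C)C | intermediate
16 | cis-fused cycloadduct, 2-aryl-5,5-dimethoxy-4a-(phenylsulfinyl)-7-(trimethylsilyloxy)-4a,5,8,8a-tetrahydro-4H-chromen-4-one with aryl = 3-[5,7-bis(benzyloxy)-2-(4-benzyloxyphenyl)-4-oxo-4H-chromen-8-yl]-4,5-dimethoxyphenyl (racemic, sulfinyl group and C8a hydrogen cis, sulfur configuration unassigned; not isolated) | COC1(OC)C=C(O[Si](C)(C)C)C[C@@H]2OC(-c3cc(OC)c(OC)c(-c4c(OCc5ccccc5)cc(OCc5ccccc5)c5c(=O)cc(-c6ccc(OCc7ccccc7)cc6)oc45)c3)=CC(=O)[C@]12S(=O)c1ccccc1 | intermediate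
17 | dihydrochromenone ketal, 2-aryl-5,5-dimethoxy-7-(trimethylsilyloxy)-5,8-dihydro-4H-chromen-4-one with the same aryl group (not isolated) | COC1(OC)C=C(O[Si](C)(C)C)Cc2oc(-c3cc(OC)c(OC)c(-c4c(OCc5ccccc5)cc(OCc5ccccc5)c5c(=O)cc(-c6ccc(OCc7ccccc7)cc6)oc45)c3)cc(=O)c21 | intermediate
18 | 7-O-trimethylsilyl ether of 19 (not isolated) | COc1cc(O[Si](C)(C)C)cc2oc(-c3cc(OC)c(OC)c(-c4c(OCc5ccccc5)cc(OCc5ccccc5)c5c(=O)cc(-c6ccc(OCc7ccccc7)cc6)oc45)c3)cc(=O)c12 | intermediate
19 | 5,7-bis(benzyloxy)-2-[4-(benzyloxy)phenyl]-8-[5-(7-hydroxy-5-methoxy-4-oxo-4H-chromen-2-yl)-2,3-dimethoxyphenyl]-4H-chromen-4-one | COc1cc(O)cc2oc(-c3cc(OC)c(OC)c(-c4c(OCc5ccccc5)cc(OCc5ccccc5)c5c(=O)cc(-c6ccc(OCc7ccccc7)cc6)oc45)c3)cc(=O)c12 | intermediate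
20 | 5'-methoxybilobetin, 8-[5-(5,7-dihydroxy-4-oxo-4H-chromen-2-yl)-2,3-dimethoxyphenyl]-5,7-dihydroxy-2-(4-hydroxyphenyl)-4H-chromen-4-one | COc1cc(-c2cc(=O)c3c(O)cc(O)cc3o2)cc(-c2c(O)cc(O)c3c(=O)cc(-c4ccc(O)cc4)oc23)c1OC | target

**Step count**

Total step count: 12.
Longest linear sequence: 7 steps (steps 3, 5, 6, 7, 8, 11 and 12 from compound 4; equally long from compound 6 through step 4).

**Steps most likely to fail**

1. Step 11, the one step that goes beyond known chemistry. The diene may be consumed by hydrolysis or by conjugate addition without ring closure before the hindered C4a–C5 bond forms, the orientation may leak towards the reverse regiochemistry, or the sulfinyl pyranone may decompose on heating before it is intercepted. The fallback uses only known chemistry: ring A is brought in ready-made and only ring C is closed, by a Baker–Venkataraman sequence. It sets out from acid chloride 7 and iodide 3 and rejoins the route at the target 20.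
   - Acid chloride 7 would acylate commercial 1-[2,4-bis(benzyloxy)-6-hydroxyphenyl]ethanone (pyridine, DMAP, CH2Cl2) to give 2-acetyl-3,5-bis(benzyloxy)phenyl 3-bromo-4,5-dimethoxybenzoate F1.
   - KOH in pyridine at 50 °C would bring about the acyl shift to 1-[2,4-bis(benzyloxy)-6-hydroxyphenyl]-3-(3-bromo-4,5-dimethoxyphenyl)propane-1,3-dione F2.
   - Cyclodehydration (p-TsOH, toluene, 80 °C) would close 5,7-bis(benzyloxy)-2-(3-bromo-4,5-dimethoxyphenyl)-4H-chromen-4-one F3.
   - Miyaura borylation under the conditions of step 6 would give 5,7-bis(benzyloxy)-2-[3,4-dimethoxy-5-(4,4,5,5-tetramethyl-1,3,2-dioxaborolan-2-yl)phenyl]-4H-chromen-4-one F4.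
   - Suzuki–Miyaura coupling of this boronate with iodide 3 under the conditions of step 7 would give the pentabenzyl ether 5,7-bis(benzyloxy)-2-[4-(benzyloxy)phenyl]-8-{5-[5,7-bis(benzyloxy)-4-oxo-4H-chromen-2-yl]-2,3-dimethoxyphenyl}-4H-chromen-4-one F5.
   - Hydrogenolysis (H2, Pd/C, THF–MeOH, rt) would then release 20 without any methyl ether cleavage.

2. Step 7. Transmetalation at the doubly ortho-flanked C8–palladium centre may be slow enough for protodeboronation of the ortho-alkoxy boronate and hydroxide-induced opening of the pyranone ring to take over. The fallback replaces the base-dependent boron coupling by a fluoride-promoted Stille coupling under non-hydrolytic conditions. It sets out from bromide 9 and rejoins the route at 11.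
   - Stannylation of 9 with hexamethylditin (Pd(PPh3)4, toluene, 100 °C) would give 2-[3,4-dimethoxy-5-(trimethylstannyl)phenyl]-5-(phenylsulfanyl)-4H-pyran-4-one F6.
   - Coupling of F6 with iodide 3 (Pd(P(t-Bu)3)2, CsF, 1,4-dioxane, 90 °C) would give 11.

3. Step 12. The large excess of BCl3 needed to clear four ethers in one operation may also attack the crowded C4' methyl ether, and benzyl cations may escape the scavenger and alkylate the phloroglucinol rings. The fallback separates the two events so that the benzyl groups leave reductively and only the chelation-controlled demethylation uses a Lewis acid. It sets out from 19 and rejoins the route at 20.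
   - Hydrogenolysis of 19 (H2, Pd/C, THF–MeOH, rt) would give 5,7-dihydroxy-8-[5-(7-hydroxy-5-methoxy-4-oxo-4H-chromen-2-yl)-2,3-dimethoxyphenyl]-2-(4-hydroxyphenyl)-4H-chromen-4-one F7.
   - MgI2·OEt2 (THF–toluene, 60 °C), which acts only where magnesium can chelate between the C4 carbonyl and the peri oxygen, would then cleave the C5 methyl ether of F7 to give 20.

Further compounds
F1 | step 11 | 2-acetyl-3,5-bis(benzyloxy)phenyl 3-bromo-4,5-dimethoxybenzoate | COc1cc(C(=O)Oc2cc(OCc3ccccc3)cc(OCc3ccccc3)c2C(C)=O)cc(Br)c1OC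
F2 | step 11 | 1-[2,4-bis(benzyloxy)-6-hydroxyphenyl]-3-(3-bromo-4,5-dimethoxyphenyl)propane-1,3-dione | COc1cc(C(=O)CC(=O)c2c(O)cc(OCc3ccccc3)cc2OCc2ccccc2)cc(Br)c1OC
F3 | step 11 | 5,7-bis(benzyloxy)-2-(3-bromo-4,5-dimethoxyphenyl)-4H-chromen-4-one | COc1cc(-c2cc(=O)c3c(OCc4ccccc4)cc(OCc4ccccc4)cc3o2)cc(Br)c1OC
F4 | step 11 | 5,7-bis(benzyloxy)-2-[3,4-dimethoxy-5-(4,4,5,5-tetramethyl-1,3,2-dioxaborolan-2-yl)phenyl]-4H-chromen-4-one | COc1cc(-c2cc(=O)c3c(OCc4ccccc4)cc(OCc4ccccc4)cc3o2)cc(B2OC(C)(C)C(C)(C)O2)c1OC
F5 | step 11 | 5,7-bis(benzyloxy)-2-[4-(benzyloxy)phenyl]-8-{5-[5,7-bis(benzyloxy)-4-oxo-4H-chromen-2-yl]-2,3-dimethoxyphenyl}-4H-chromen-4-one | COc1cc(-c2cc(=O)c3c(OCc4ccccc4)cc(OCc4ccccc4)cc3o2)cc(-c2c(OCc3ccccc3)cc(OCc3ccccc3)c3c(=O)cc(-c4ccc(OCc5ccccc5)cc4)oc23)c1OC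
F6 | step 7 | 2-[3,4-dimethoxy-5-(trimethylstannyl)phenyl]-5-(phenylsulfanyl)-4H-pyran-4-one | COc1cc(-c2cc(=O)c(Sc3ccccc3)co2)cc([Sn](C)(C)C)c1OC
F7 | step 12 | 5,7-dihydroxy-8-[5-(7-hydroxy-5-methoxy-4-oxo-4H-chromen-2-yl)-2,3-dimethoxyphenyl]-2-(4-hydroxyphenyl)-4H-chromen-4-one | COc1cc(O)cc2oc(-c3cc(OC)c(OC)c(-c4c(O)cc(O)c5c(=O)cc(-c6ccc(O)cc6)oc45)c3)cc(=O)c12
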